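all flasks: substrate 0.50 M
- alder: partner 0.70 equiv; free catalyst 0.27 mol%; temperature −35 °C; run made earlier
- oak: partner 0.70 equiv; free catalyst 1.3 mol%; temperature −20 °C; run made earlier
- zeta: partner 0.700 equiv; free catalyst 0.5 mol%; temperature −20 °C; time 15 h
- beta: partner 0.700 equiv; free catalyst 1.5 mol%; temperature −20 °C; time 50 h

| run | time / h | product / % |
|---|---|---|
| alder | 2.00 | 0 |
| alder | 4.00 | 1.1 |
| alder | 6.00 | 0.9 |
| alder | 8.00 | 1.1 |
| alder | 10.0 | 2.1 |
| alder | 12.0 | 2.3 |
| alder | 15.0 | 4.2 |
| oak | 0.417 | 0.6 |
| oak | 1.00 | 3.4 |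
| oak | 2.00 | 6.3 |
| oak | 3.00 | 9.5 |
| oak | 5.00 | 15.0 |
| oak | 6.00 | 17.3 |
| oak | 8.00 | 22.9 |

(each reading ± 0.5 percentage points)

- steps under discussion: substrate + free catalyst <-> catalyst intermediate A; catalyst intermediate D -> free catalyst + product; catalyst intermediate C <-> by-product + catalyst intermediate D; catalyst intermediate A <-> catalyst intermediate B; partner + catalyst intermediate B <-> catalyst intermediate C

* which one finishes higher in amount of product, in percent of the substrate charged ("neither" within 2 percentage points) (zeta / beta / neither)
* amount of product at the end, in percent of the substrate charged, zeta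
* amount of product at the end, in percent of the substrate charged, beta

- Start from amounts. Along the listed steps each product takes one partner, and the partner charge is 0.700 equiv on substrate. So partner is the limiting reagent, and 70.0% of the substrate charged is your ceiling for beta.
- Oak ran at −20 °C, like both new flasks, so read oak and leave the colder alder aside. Assume that the rate follows the catalyst loading.
- Assume too that the rate follows the partner left. Then the partner left halves at a fixed interval. Oak's last reading, 22.9% at 8.00 h, gives 14.0 h: this is the partner half-life at oak's loading, and it carries the scatter of that reading.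
- Test it on another oak reading. At 5.00 h it gives 15.4%, and oak read 15.0%.
- Scale it by loading. Beta's half-life is 12.1 h, so 50 h leaves 5.74% of the partner and makes 66.0% product. Zeta's is 36.4 h, which gives 17.4% at 15 h.
- For a floor, let substrate slow the rate as well. Integrated, the logarithm of substrate left over partner left, each as a share of its charge, grows in step with loading times time. Oak's ratio is 1.15, and beta has 7.21 times oak's loading times time. That gives 2.67 for beta, or 59.3% product.
- So your bracket for beta runs from 59.3% to 70.0%. This reckoning commits to 66.0%, and to beta as the higher flask.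
- The forecast says beta, with 16.5% for zeta and 60% for beta, “with possible catalyst deactivation as the main uncertainty”. Its beta lies inside the bracket, lower than this reckoning.
- The flasks give beta as the higher: 17.6% for zeta and 66.5% for beta, which is 6.5 percentage points above the forecast.

    substrate + free catalyst ⇌ catalyst intermediate A (K = 6.00 M⁻¹, k = 0.0165 M⁻¹ s⁻¹, Ea = 54.0 kJ mol⁻¹, ΔH = −54.0 kJ mol⁻¹)
    catalyst intermediate D → free catalyst + product (k = 0.00855 s⁻¹, Ea = 66.0 kJ mol⁻¹)
    catalyst intermediate C ⇌ by-product + catalyst intermediate D (K = 1.37 M, k = 0.00779 s⁻¹, Ea = 73.0 kJ mol⁻¹, ΔH = −22.0 kJ mol⁻¹)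
    catalyst intermediate A ⇌ catalyst intermediate B (K = 0.108, k = 0.00821 s⁻¹, Ea = 72.0 kJ mol⁻¹, ΔH = −45.0 kJ mol⁻¹)
    partner + catalyst intermediate B ⇌ catalyst intermediate C (K = 31.2 M⁻¹, k = 0.0575 M⁻¹ s⁻¹, Ea = 58.0 kJ mol⁻¹, ΔH = −20.0 kJ mol⁻¹)
    (constants at −20 °C)

- Beta's 50 h spans 4.13 partner half-lives of 12.1 h, which by this reckoning leaves 5.74% of the partner, where beta holds 4.91%. Zeta, with a half-life of 36.4 h, has run 4.12 half-lives by 150 h, and there zeta holds 4.83% of its partner and 66.6% product.

(The earlier runs and the new flask stem from a simulated flask on assumed constants.)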